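## Retrosynthetic overview

1. Target 31 ⇐ chromenequinone 30 (dithionite reduction) ⇐ 5-chromenol 29. A Teuber oxidation puts in the C8 oxygen last.
2. The pyran ring is the last ring formed. It comes from aryl–O closure of Z-allylic tertiary alcohol 27, made by Sonogashira coupling of alkynol 21 with bromo-iodoarene 25 and semihydrogenation. The C2–O bond is never broken.
3. The C2 carbinol of 21 ⇐ Sharpless epoxidation of E-allylic alcohol 17 ⇐ carboalumination of enyne 14.
4. Enyne 14 ⇐ Peterson methylenation and Eschenmoser–Tanabe fragmentation of octalone 9. This temporary second carbocycle is closed by aldol condensation only to lock the secondary methyl trans to the angular methyl, and is then cut open again.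
5. Key C–C bond: quaternary ring carbon to side-chain CH2. It is made by intermolecular asymmetric Michael addition of the (S)-1-phenylethylamine imine of 2,6-dimethylcyclohexanone (ring bought) to methyl vinyl ketone.

Assumption: the SMILES is read as (2S) at the chromene carbon and (1R,3R) in the carbocycle (ring methyls trans), and the air- and light-sensitive chromene hydroquinone is handled under argon in the dark.

## Route

Step 1
Reactants: 1 2,6-dimethylcyclohexanone (cis/trans mixture); 2 (S)-(−)-1-phenylethylamine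
Product: 3 (1S)-N-(2,6-dimethylcyclohexylidene)-1-phenylethanamine (ring epimers)
Conditions: p-TsOH·H2O (1 mol %), toluene, reflux, Dean–Stark, 24–48 h; distillation
Reagents that add atoms: none
Why: Acid-catalysed ketimine condensation driven by azeotropic water removal, in which the ring α-carbons scramble by imine–enamine tautomerism and the only fixed stereocentre is the (S)-carbon bought with the amine.

Step 2
Reactants: 3 imine; 4 methyl vinyl ketone
Product: 7 (2R)-2,6-dimethyl-2-(3-oxobutyl)cyclohexanone (C6 epimers), via secondary enamine 5 (not isolated), via Michael adduct imine 6 (not isolated)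
Conditions: 4 (1.1 equiv), toluene, 40 °C, 3–5 d, N2; then 20 % aq AcOH, rt, 2 h
Reagents that add atoms: water, O
Why: Asymmetric Michael addition of a chiral imine through its secondary enamine tautomer (d'Angelo–Pfau deracemising alkylation), where the enone is attacked in a compact chair-like aza-ene transition state with internal N–H transfer on the enamine face anti to the phenyl group of the (S)-auxiliary, which forms the ring-to-side-chain C–C bond and sets the quaternary carbon as R while C6 stays epimerisable and is fixed in step 3.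

Step 3
Reactants: 7 (2R)-2,6-dimethyl-2-(3-oxobutyl)cyclohexanone
Product: 9 (4aR,8R)-4a,8-dimethyl-4,4a,5,6,7,8-hexahydronaphthalen-2(3H)-one, via bicyclic ketol 8 (not isolated)
Conditions: NaOMe (0.3 equiv), MeOH, rt → 60 °C, 12 h; low-temperature crystallisation from pentane to upgrade ee
Reagents that add atoms: none
Why: Intramolecular aldol condensation (second half of a Robinson annulation) under equilibrating conditions, in which C8 epimerises through the enolate and the extended dienolate and the isomer with the equatorial C8 methyl trans to the axial angular methyl wins because the cis isomer suffers a 1,3-diaxial Me/Me contact, so C8 is set as R relative to C4a.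

Step 4
Reactants: 9 octalone
Product: 10 (4aR,8R)-1,8a-epoxy-4a,8-dimethyloctahydronaphthalen-2(1H)-one (both epoxide faces, used together)
Conditions: 30 % H2O2 (5 equiv), 4 M NaOH (0.5 equiv), MeOH, 0 °C → rt, 24 h
Reagents that add atoms: hydrogen peroxide, OO
Why: Weitz–Scheffer nucleophilic epoxidation touches only the electron-poor enone C=C, and the epoxide configuration is of no consequence because both epoxide carbons lose their stereochemistry in step 5.

Step 5
Reactants: 10 epoxy ketone
Product: 12 (2R,6R)-2-(but-3-yn-1-yl)-2,6-dimethylcyclohexanone, via epoxy tosylhydrazone 11 (not isolated)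
Conditions: TsNHNH2 (1.1 equiv), AcOH/CH2Cl2 1:1, −20 °C (12 h) → rt (4 h)
Reagents that add atoms: none
Why: Eschenmoser–Tanabe fragmentation of the epoxy tosylhydrazone cleaves the C1–C8a bond and unveils the ring ketone and a terminal alkyne that keeps all four side-chain carbons, and the cold, weakly acidic medium leaves the α-methyl stereocentre (6R, trans to the C2 methyl) untouched.

Step 6
Reactants: 12 alkynyl ketone
Product: 13 (2R,6R)-2-(but-3-yn-1-yl)-2,6-dimethyl-1-[(trimethylsilyl)methyl]cyclohexanol
Conditions: anhydrous CeCl3 (3.5 equiv), TMSCH2Li (3.5 equiv), THF, −78 °C; then 12, −78 → 0 °C; H2O work-up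
Reagents that add atoms: (trimethylsilyl)methyllithium, [Li]C[Si](C)(C)C
Why: First half of a Peterson olefination in its organocerium variant, where the oxophilic and nearly non-basic cerium reagent adds to the hindered ketone instead of enolising it so that 6R is not epimerised, and the new carbinol carbon (attack anti to the axial C2 methyl) is destroyed again in step 7.

Step 7
Reactants: 13 β-hydroxysilane
Product: 14 (1R,3R)-1-(but-3-yn-1-yl)-1,3-dimethyl-2-methylidenecyclohexane
Conditions: KH (3 equiv), THF, 0 °C → rt, 2 h; H2O quench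
Reagents that add atoms: none
Why: Base-induced syn-elimination of the potassium β-silyl alkoxide (Peterson elimination) can only give the exocyclic methylene and touches neither ring stereocentre.

Step 8
Reactants: 14 enyne
Product: 17 (2E)-5-[(1R,3R)-1,3-dimethyl-2-methylidenecyclohexyl]-3-methylpent-2-en-1-ol, via vinylalane 15 (not isolated), via lithium alanate 16 (not isolated)
Conditions: AlMe3 (3 equiv), Cp2ZrCl2 (0.25 equiv), CH2Cl2, 0 °C → rt, 12 h; volatiles removed; hexane/THF, n-BuLi (1.1 equiv), −78 → 0 °C; (CH2O)n (4 equiv), rt; aqueous work-up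
Reagents that add atoms: trimethylaluminium, C[Al](C)C; paraformaldehyde (as formaldehyde), C=O
Why: Negishi zirconium-catalysed syn-carboalumination puts methyl on the internal and aluminium on the terminal alkyne carbon (E above 98 %), the derived alanate is hydroxymethylated with retention of alkene geometry, and the hindered 1,1-disubstituted ring alkene is inert.

Step 9
Reactants: 17 E-allylic alcohol
Product: 18 {(2S,3S)-3-[2-((1R,3R)-1,3-dimethyl-2-methylidenecyclohexyl)ethyl]-3-methyloxiran-2-yl}methanol
Conditions: Ti(OiPr)4 (10 mol %), L-(+)-diethyl tartrate (13 mol %), t-BuOOH (2 equiv, decane), 4 Å MS, CH2Cl2, −20 °C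
Reagents that add atoms: tert-butyl hydroperoxide, CC(C)(C)OO
Why: Sharpless asymmetric epoxidation oxidises only the alkene of the titanium-bound allylic alcohol, and L-(+)-tartrate delivers oxygen to the face that gives the (2S,3S)-epoxide exactly as with geraniol, so reagent control sets the future chromene C2–O bond as S.

Step 10
Reactants: 18 epoxy alcohol
Product: 19 (2S,3R)-3-(chloromethyl)-2-[2-((1R,3R)-1,3-dimethyl-2-methylidenecyclohexyl)ethyl]-2-methyloxirane
Conditions: PPh3 (1.5 equiv), NaHCO3 (0.3 equiv), CCl4, reflux, 3 h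
Reagents that add atoms: carbon tetrachloride, ClC(Cl)(Cl)Cl
Why: Appel reaction, an SN2 displacement at the primary carbinol under buffered neutral conditions that leaves the epoxide and both of its stereocentres in place (only the CIP label of the CH carbon changes).

Step 11
Reactants: 19 epoxy chloride
Product: 21 (3S)-5-[(1R,3R)-1,3-dimethyl-2-methylidenecyclohexyl]-3-methylpent-1-yn-3-ol, via lithium chlorovinyl alkoxide 20 (not isolated)
Conditions: n-BuLi (3.5 equiv), THF, −78 → −30 °C, 2 h; H2O quench
Reagents that add atoms: none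
Why: Base-induced double elimination of a 2,3-epoxy chloride (Takano–Yadav alkynol synthesis), where deprotonation of CH2Cl opens the epoxide to a chlorovinyl alkoxide that loses HCl to the alkyne, and the tertiary C–O bond is never broken so S is retained.

Step 12
Reactants: 22 5-bromo-2-methoxyphenol
Product: 23 4-bromo-1-methoxy-2-(methoxymethoxy)benzene
Conditions: MOMCl (1.3 equiv), iPr2NEt (1.6 equiv), CH2Cl2, 0 °C → rt
Reagents that add atoms: chloromethyl methyl ether, COCCl
Why: Simple O-alkylation of the phenol (Williamson-type) installs a base-stable acetal that also serves as the directing group for step 13.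

Step 13
Reactants: 23 MOM ether
Product: 25 1-bromo-2-iodo-4-methoxy-3-(methoxymethoxy)benzene, via aryllithium 24 (not isolated)
Conditions: LDA (1.15 equiv), THF, −78 °C, 45 min; I2 (1.3 equiv), THF, −78 °C → rt
Reagents that add atoms: iodine, II
Why: Directed ortho-metalation, in which the C–H flanked by OMOM and Br is by far the most acidic, the amide base does not undergo Br/Li exchange, the o-bromoaryllithium keeps its LiBr at −78 °C, and iodine traps it at that carbon.

Step 14
Reactants: 21 tertiary propargylic alcohol; 25 bromo-iodoarene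
Product: 26 (3S)-1-[6-bromo-3-methoxy-2-(methoxymethoxy)phenyl]-5-[(1R,3R)-1,3-dimethyl-2-methylidenecyclohexyl]-3-methylpent-1-yn-3-ol
Conditions: PdCl2(PPh3)2 (3 mol %), CuI (6 mol %), Et3N/THF 1:1 (degassed), rt → 45 °C, 12 h
Reagents that add atoms: none
Why: Sonogashira coupling, in which zerovalent palladium inserts into C–I far faster than into C–Br, free tertiary propargylic alcohols are standard partners, and no stereocentre is involved.

Step 15
Reactants: 26 aryl alkyne
Product: 27 (1Z,3S)-1-[6-bromo-3-methoxy-2-(methoxymethoxy)phenyl]-5-[(1R,3R)-1,3-dimethyl-2-methylidenecyclohexyl]-3-methylpent-1-en-3-ol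
Conditions: H2 (1 atm), Pd/CaCO3 poisoned with Pb(OAc)2 (Lindlar catalyst), quinoline, EtOAc, rt, stopped after 1.0 equiv H2
Reagents that add atoms: none
Why: Lindlar semihydrogenation delivers both hydrogens syn to give the Z-alkene, and the poisoned catalyst leaves the hindered exocyclic methylene and the aryl bromide alone.

Step 16
Reactants: 27 Z-allylic tertiary alcohol
Product: 28 (2S)-2-{2-[(1R,3R)-1,3-dimethyl-2-methylidenecyclohexyl]ethyl}-6-methoxy-5-(methoxymethoxy)-2-methyl-2H-chromene
Conditions: Pd(OAc)2 (5 mol %), 2-(di-tert-butylphosphino)-1,1'-binaphthyl (7 mol %), Cs2CO3 (1.5 equiv), toluene, 75 °C, dark, 12–24 h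
Reagents that add atoms: none
Why: Buchwald-type palladium-catalysed intramolecular C–O coupling forms the aryl–oxygen bond from a tertiary alkoxide that has no β-hydrogen and is held next to the metal by the Z-alkene, and since the alkyl C2–O bond is not broken the S configuration is retained.

Step 17
Reactants: 28 chromene MOM ether
Product: 29 (2S)-2-{2-[(1R,3R)-1,3-dimethyl-2-methylidenecyclohexyl]ethyl}-6-methoxy-2-methyl-2H-chromen-5-ol
Conditions: NaHSO4·SiO2, wet CH2Cl2, rt, 1–2 h, dark
Reagents that add atoms: none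
Why: Mild heterogeneous acid-catalysed acetal hydrolysis that is selective for phenolic MOM ethers and too weak to protonate the exocyclic alkene or to ionise the chromene C2–O bond.

Step 18
Reactants: 29 chromen-5-ol
Product: 30 (2S)-2-{2-[(1R,3R)-1,3-dimethyl-2-methylidenecyclohexyl]ethyl}-6-methoxy-2-methyl-2H-chromene-5,8-dione
Conditions: (KSO3)2NO (2.5 equiv), KH2PO4 buffer, acetone/H2O, rt, 1–3 h, dark
Reagents that add atoms: potassium nitrosodisulfonate (Fremy's salt), [K+].[K+].[O]N(S(=O)(=O)[O-])S(=O)(=O)[O-]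
Why: Teuber oxidation, in which the phenoxyl radical is captured by a second nitroxyl at the only free para position (C8–H) to give the p-quinone, while both alkenes and all stereocentres are inert to this radical.

Step 19
Reactants: 30 chromenequinone
Product: 31 target, (2S)-2-{2-[(1R,3R)-1,3-dimethyl-2-methylidenecyclohexyl]ethyl}-6-methoxy-2-methyl-2H-chromene-5,8-diol
Conditions: Na2S2O4 (5 equiv), Et2O/H2O, rt, 10 min, Ar, dark
Reagents that add atoms: none
Why: Two-electron quinone-to-hydroquinone reduction by dithionite under neutral two-phase conditions changes nothing but the two carbonyl groups.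

## Compound list

1 | 2,6-dimethylcyclohexanone (cis/trans mixture) | CC1CCCC(C)C1=O | starting material
2 | (S)-(−)-1-phenylethylamine | C[C@H](N)c1ccccc1 | starting material
3 | (1S)-N-(2,6-dimethylcyclohexylidene)-1-phenylethanamine (ring epimers) | C[C@H](N=C1C(C)CCCC1C)c1ccccc1 | intermediate
4 | methyl vinyl ketone | C=CC(C)=O | starting material
5 | 2,6-dimethyl-N-[(1S)-1-phenylethyl]cyclohex-1-en-1-amine (not isolated) | C[C@H](NC1=C(C)CCCC1C)c1ccccc1 | intermediate
6 | 4-[(1R)-1,3-dimethyl-2-{[(1S)-1-phenylethyl]imino}cyclohexyl]butan-2-one (not isolated) | C[C@H](N=C1C(C)CCC[C@]1(C)CCC(C)=O)c1ccccc1 | intermediate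
7 | (2R)-2,6-dimethyl-2-(3-oxobutyl)cyclohexanone (C6 epimers) | O=C1C(C)CCC[C@]1(C)CCC(C)=O | intermediate
8 | (4aR)-8a-hydroxy-4a,8-dimethyloctahydronaphthalen-2(1H)-one (not isolated, C8 and C8a equilibrating) | O=C1CC2(O)C(C)CCC[C@]2(C)CC1 | intermediate
9 | (4aR,8R)-4a,8-dimethyl-4,4a,5,6,7,8-hexahydronaphthalen-2(3H)-one | O=C1C=C2[C@H](C)CCC[C@]2(C)CC1 | intermediate
10 | (4aR,8R)-1,8a-epoxy-4a,8-dimethyloctahydronaphthalen-2(1H)-one (both epoxide faces) | O=C1C2OC23[C@H](C)CCC[C@]3(C)CC1 | intermediate
11 | p-toluenesulfonylhydrazone of 10 (not isolated) | Cc1ccc(S(=O)(=O)NN=C2C3OC34[C@H](C)CCC[C@]4(C)CC2)cc1 | intermediate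
12 | (2R,6R)-2-(but-3-yn-1-yl)-2,6-dimethylcyclohexanone | O=C1[C@H](C)CCC[C@]1(C)CCC#C | intermediate
13 | (2R,6R)-2-(but-3-yn-1-yl)-2,6-dimethyl-1-[(trimethylsilyl)methyl]cyclohexanol (C1 inconsequential) | C[Si](C)(C)CC1(O)[C@H](C)CCC[C@]1(C)CCC#C | intermediate
14 | (1R,3R)-1-(but-3-yn-1-yl)-1,3-dimethyl-2-methylidenecyclohexane | C=C1[C@H](C)CCC[C@]1(C)CCC#C | intermediate
15 | (E)-vinyl(dimethyl)alane (not isolated) | C=C1[C@H](C)CCC[C@]1(C)CC/C(C)=C/[Al](C)C | intermediate
16 | lithium butyl(dimethyl)vinylalanate (not isolated) | [Li+].C=C1[C@H](C)CCC[C@]1(C)CC/C(C)=C/[Al-](C)(C)CCCC | intermediate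
17 | (2E)-5-[(1R,3R)-1,3-dimethyl-2-methylidenecyclohexyl]-3-methylpent-2-en-1-ol | C=C1[C@H](C)CCC[C@]1(C)CC/C(C)=C/CO | intermediate
18 | {(2S,3S)-3-[2-((1R,3R)-1,3-dimethyl-2-methylidenecyclohexyl)ethyl]-3-methyloxiran-2-yl}methanol | C=C1[C@H](C)CCC[C@]1(C)CC[C@]1(C)O[C@H]1CO | intermediate
19 | (2S,3R)-3-(chloromethyl)-2-[2-((1R,3R)-1,3-dimethyl-2-methylidenecyclohexyl)ethyl]-2-methyloxirane | C=C1[C@H](C)CCC[C@]1(C)CC[C@]1(C)O[C@H]1CCl | intermediate
20 | lithium (3S)-1-chloro-5-[(1R,3R)-1,3-dimethyl-2-methylidenecyclohexyl]-3-methylpent-1-en-3-olate (not isolated) | [Li+].C=C1[C@H](C)CCC[C@]1(C)CC[C@](C)([O-])C=CCl | intermediate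
21 | (3S)-5-[(1R,3R)-1,3-dimethyl-2-methylidenecyclohexyl]-3-methylpent-1-yn-3-ol | C=C1[C@H](C)CCC[C@]1(C)CC[C@](C)(O)C#C | intermediate
22 | 5-bromo-2-methoxyphenol | COc1ccc(Br)cc1O | starting material
23 | 4-bromo-1-methoxy-2-(methoxymethoxy)benzene | COCOc1cc(Br)ccc1OC | intermediate
24 | [6-bromo-3-methoxy-2-(methoxymethoxy)phenyl]lithium (not isolated) | COCOc1c([Li])c(Br)ccc1OC | intermediate
25 | 1-bromo-2-iodo-4-methoxy-3-(methoxymethoxy)benzene | COCOc1c(I)c(Br)ccc1OC | intermediate
26 | (3S)-1-[6-bromo-3-methoxy-2-(methoxymethoxy)phenyl]-5-[(1R,3R)-1,3-dimethyl-2-methylidenecyclohexyl]-3-methylpent-1-yn-3-ol | C=C1[C@H](C)CCC[C@]1(C)CC[C@](C)(O)C#Cc1c(Br)ccc(OC)c1OCOC | intermediate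
27 | (1Z,3S)-1-[6-bromo-3-methoxy-2-(methoxymethoxy)phenyl]-5-[(1R,3R)-1,3-dimethyl-2-methylidenecyclohexyl]-3-methylpent-1-en-3-ol | C=C1[C@H](C)CCC[C@]1(C)CC[C@](C)(O)/C=C\c1c(Br)ccc(OC)c1OCOC | intermediate
28 | (2S)-2-{2-[(1R,3R)-1,3-dimethyl-2-methylidenecyclohexyl]ethyl}-6-methoxy-5-(methoxymethoxy)-2-methyl-2H-chromene | C=C1[C@H](C)CCC[C@]1(C)CC[C@@]1(C)C=Cc2c(OCOC)c(OC)ccc2O1 | intermediate
29 | (2S)-2-{2-[(1R,3R)-1,3-dimethyl-2-methylidenecyclohexyl]ethyl}-6-methoxy-2-methyl-2H-chromen-5-ol | C=C1[C@H](C)CCC[C@]1(C)CC[C@@]1(C)C=Cc2c(O)c(OC)ccc2O1 | intermediate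
30 | (2S)-2-{2-[(1R,3R)-1,3-dimethyl-2-methylidenecyclohexyl]ethyl}-6-methoxy-2-methyl-2H-chromene-5,8-dione | C=C1[C@H](C)CCC[C@]1(C)CC[C@@]1(C)C=CC2=C(O1)C(=O)C=C(OC)C2=O | intermediate
31 | (2S)-2-{2-[(1R,3R)-1,3-dimethyl-2-methylidenecyclohexyl]ethyl}-6-methoxy-2-methyl-2H-chromene-5,8-diol | C=C1[C@H](C)CCC[C@]1(C)CC[C@@]1(C)C=Cc2c(O)c(OC)cc(O)c2O1 | target

## Counts and risks

Total step count: 19.
Longest linear sequence: 17 (steps 1–11 and 14–19). The arene branch is steps 12–13.

**Step 2.** The Michael donor carries a methyl group on both α-carbons. The addition is therefore slow, a second addition at C6 is conceivable, and the selectivity may fall below that of the parent system. The fallback keeps the same bond construction but uses the less hindered donor and adds the second methyl later. It sets out from 2 and 4. Commercial 2-methylcyclohexanone F1 is condensed with 2 to ketimine F2, which adds to 4 to give adduct imine F3. Aqueous AcOH hydrolyses this to (R)-2-methyl-2-(3-oxobutyl)cyclohexanone F4. The side-chain ketone is masked selectively (TMSOCH2CH2OTMS, cat. TMSOTf, CH2Cl2, −78 °C) as dioxolane F5. LDA/MeI methylates the only enolisable ring position to give methylated ketal F6 (C6 epimers). Aqueous HCl in acetone then returns diketone 7, where the route is rejoined and step 3 fixes C6 as before.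

**Step 6.** A bulky nucleophile must add to a 2,2,6-trisubstituted ketone whose α-stereocentre can epimerise. The fallback brings in the methylene carbon as a small, weakly basic sulfur ylide and removes the oxygen afterwards. It sets out from 12. Dimethylsulfonium methylide (Me3SI, NaH, DMSO/THF, 0 °C) gives spiro-epoxide F7. LiPPh2 opens it at the CH2 terminus and MeI quaternises phosphorus to give β-oxido phosphonium betaine F8. This collapses by syn-elimination (Vedejs-type epoxide deoxygenation) to enyne 14, where the route is rejoined, so steps 6 and 7 are both replaced.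

**Step 16.** The C–O coupling is run on a conjugated Z-alkenyl tether with an electron-rich aryl bromide. The fallback closes the ring on a saturated tether and introduces the C3=C4 double bond last. It sets out from 21 and 25. Lindlar semihydrogenation of 21 gives vinyl carbinol F9. 9-BBN hydroborates only its monosubstituted alkene to B-alkyl borane F10. A B-alkyl Suzuki–Miyaura coupling at the C–I bond of 25 (PdCl2(dppf), Cs2CO3, DMF/THF/H2O, rt) gives bromoaryl tertiary alcohol F11. The same palladium-catalysed etherification on this flexible sp3 tether gives chroman F12. DDQ dehydrogenation (benzene, reflux) through the oxygen-stabilised C4 benzylic cation then delivers chromene 28, where the route is rejoined.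

## Further compounds

F1 | step 2 | 2-methylcyclohexanone | CC1CCCCC1=O
F2 | step 2 | (1S)-N-(2-methylcyclohexylidene)-1-phenylethanamine | C[C@H](N=C1CCCCC1C)c1ccccc1
F3 | step 2 | 4-[(1R)-1-methyl-2-{[(1S)-1-phenylethyl]imino}cyclohexyl]butan-2-one | C[C@H](N=C1CCCC[C@]1(C)CCC(C)=O)c1ccccc1
F4 | step 2 | (R)-2-methyl-2-(3-oxobutyl)cyclohexanone | O=C1CCCC[C@]1(C)CCC(C)=O
F5 | step 2 | (R)-2-methyl-2-[2-(2-methyl-1,3-dioxolan-2-yl)ethyl]cyclohexanone | O=C1CCCC[C@]1(C)CCC1(C)OCCO1
F6 | step 2 | (2R)-2,6-dimethyl-2-[2-(2-methyl-1,3-dioxolan-2-yl)ethyl]cyclohexanone (C6 epimers) | O=C1C(C)CCC[C@]1(C)CCC1(C)OCCO1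
F7 | step 6 | (4R,8R)-4-(but-3-yn-1-yl)-4,8-dimethyl-1-oxaspiro[2.5]octane (spiro carbon inconsequential) | C1OC12[C@H](C)CCC[C@]2(C)CCC#C
F8 | step 6 | (2R,6R)-2-(but-3-yn-1-yl)-2,6-dimethyl-1-{[methyl(diphenyl)phosphonio]methyl}cyclohexan-1-olate | C[P+](c1ccccc1)(c1ccccc1)CC1([O-])[C@H](C)CCC[C@]1(C)CCC#C
F9 | step 16 | (3S)-5-[(1R,3R)-1,3-dimethyl-2-methylidenecyclohexyl]-3-methylpent-1-en-3-ol | C=C1[C@H](C)CCC[C@]1(C)CC[C@](C)(O)C=C
F10 | step 16 | (3R)-1-(9-borabicyclo[3.3.1]nonan-9-yl)-5-[(1R,3R)-1,3-dimethyl-2-methylidenecyclohexyl]-3-methylpentan-3-ol | C=C1[C@H](C)CCC[C@]1(C)CC[C@](C)(O)CCB1C2CCCC1CCC2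
F11 | step 16 | (3S)-1-[6-bromo-3-methoxy-2-(methoxymethoxy)phenyl]-5-[(1R,3R)-1,3-dimethyl-2-methylidenecyclohexyl]-3-methylpentan-3-ol | C=C1[C@H](C)CCC[C@]1(C)CC[C@](C)(O)CCc1c(Br)ccc(OC)c1OCOC
F12 | step 16 | (2S)-2-{2-[(1R,3R)-1,3-dimethyl-2-methylidenecyclohexyl]ethyl}-6-methoxy-5-(methoxymethoxy)-2-methylchroman | C=C1[C@H](C)CCC[C@]1(C)CC[C@@]1(C)CCc2c(OCOC)c(OC)ccc2O1
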